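## Retrosynthetic overview

1. The pyran ring is closed last, at O1–C8a, by a dehydrogenative cyclization of a (Z)-3-hydroxyalkenyl phenol through its p-quinone monoketal. Enabling feature: on the benzo ring C5–OH and C8–OMe are para, so the arene is a masked quinone monoketal whose β-carbon is C8a (still C–H), and the cis C3=C4 bond holds the C2 oxygen over C8a. The C2–O bond is never broken, so C2 is carried in enantiopure.
2. C4–C4a: Sonogashira coupling of a 6-iodo-2,3,4-trimethoxyphenyl acetate with a tertiary propargylic alcohol, then Lindlar reduction.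
3. C2 carbinol: Sharpless epoxidation of an E-allylic alcohol (from Negishi carboalumination of a terminal alkyne), then epoxy chloride fragmentation to the alkynol.
4. Cyclohexane: a chiral-imine Michael addition to butenone sets the quaternary carbon; Robinson closure to a temporary octalone sets the trans methyl by equilibration; Eschenmoser–Tanabe fragmentation reopens that ring to ketone plus butynyl chain; methylenation follows.
5. Ring order: cyclohexane (bought, stereocenters set on it), temporary cyclohexenone ring (made and cleaved), benzene ring (bought), pyran ring (last).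

Key step: step 16

Assumption (chemistry): the imine of 2,6-dimethylcyclohexanone is taken to add with the same facial sense as the imine of 2-methylcyclohexanone, the (S)-amine giving the (R)-quaternary carbon; if the sense were opposite, the (R)-amine would be used.

## Route

Step 1
Reactants: 1 2,6-dimethylcyclohexan-1-one (commercial cis/trans mixture); 2 (S)-1-phenylethylamine; 3 but-3-en-2-one
Product: 6 (2R)-2,6-dimethyl-2-(3-oxobutyl)cyclohexan-1-one (both C6 epimers), via imine 4 (not isolated), via adduct imine 5 (not isolated)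
Conditions: 1 + 2, TsOH (cat.), toluene, reflux, Dean–Stark; then 3 (1.1 equiv), THF, rt → 40 °C; then 20% aq. AcOH, rt
Reagents that add atoms: water, O
Why: Asymmetric Michael addition of a chiral 1-phenylethylamine imine: the secondary enamine tautomer should add to the enone through a compact aza-ene-like transition state on the face away from the phenyl group, which sets the quaternary carbon as R, and mild acid hydrolysis frees the ketone and the auxiliary; the C6 methyl center is left open here because step 2 equilibrates it.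

Step 2
Reactants: 6
Product: 7 (4aR,8R)-4a,8-dimethyl-4,4a,5,6,7,8-hexahydronaphthalen-2(3H)-one
Conditions: NaOMe, MeOH, rt → 60 °C
Reagents that add atoms: none
Why: Intramolecular aldol condensation (second half of a Robinson annulation); under the reversible basic conditions C8, now γ to the enone, should equilibrate through the dienolate to the equatorial methyl trans to the axial angular methyl (the cis epimer has a 1,3-diaxial methyl/methyl contact, as in 6-methyl-4-en-3-one steroids, which settle in the 6α series), setting the second ring stereocenter as R.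

Step 3
Reactants: 7
Product: 8 (4aR,8R)-1,8a-epoxy-4a,8-dimethyloctahydronaphthalen-2(1H)-one (both epoxide faces)
Conditions: 30% aq. H2O2, NaOH, MeOH, 0 → 15 °C
Reagents that add atoms: hydrogen peroxide, OO
Why: Weitz–Scheffer nucleophilic epoxidation of the enone; the configuration of the two epoxide carbons does not matter because both lose it in step 4, and C8 can no longer epimerize once the enone is gone.

Step 4
Reactants: 8
Product: 10 (2R,6R)-2-(but-3-yn-1-yl)-2,6-dimethylcyclohexan-1-one, via tosylhydrazone 9 (not isolated)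
Conditions: TsNHNH2, AcOH/CH2Cl2 (1:1), −20 °C → rt
Reagents that add atoms: none
Why: Eschenmoser–Tanabe fragmentation: the α,β-epoxy tosylhydrazone should collapse with loss of N2 and sulfinate to the ring ketone and the terminal alkyne, reopening the temporary ring without touching either stereocenter under cold, weakly acidic conditions.

Step 5
Reactants: 10
Product: 11 (1R,3R)-1-(but-3-yn-1-yl)-1,3-dimethyl-2-methylidenecyclohexane
Conditions: Zn, CH2Br2, TiCl4, THF/CH2Cl2, 0 °C → rt
Reagents that add atoms: dibromomethane, BrCBr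
Why: Takai–Lombardo methylenation with a non-basic reagent should convert the hindered, enolizable ketone into the exocyclic methylene without epimerizing the adjacent methyl-bearing carbon.

Step 6
Reactants: 11
Product: 13 (2E)-5-[(1R,3R)-1,3-dimethyl-2-methylidenecyclohexyl]-3-methylpent-2-en-1-ol, via alkenylalane 12 (not isolated)
Conditions: Me3Al (3 equiv), Cp2ZrCl2 (0.25 equiv), CH2Cl2, 0 °C → rt; then (CH2O)n, THF, 0 °C → rt; aq. potassium sodium tartrate
Reagents that add atoms: trimethylaluminium, C[Al](C)C; formaldehyde (as paraformaldehyde), C=O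
Why: Negishi zirconium-catalysed carboalumination adds methyl and aluminium syn across the terminal alkyne with methyl on the internal carbon, and the alkenylalane is hydroxymethylated with retention, which fixes the E trisubstituted alkene; the hindered 1,1-disubstituted ring alkene should not react.

Step 7
Reactants: 13
Product: 14 [(2S,3S)-3-{2-[(1R,3R)-1,3-dimethyl-2-methylidenecyclohexyl]ethyl}-3-methyloxiran-2-yl]methanol
Conditions: Ti(OiPr)4 (10 mol%), L-(+)-diethyl tartrate (12 mol%), t-BuOOH (2 equiv), 4 Å molecular sieves, CH2Cl2, −20 °C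
Reagents that add atoms: tert-butyl hydroperoxide, CC(C)(C)OO
Why: Sharpless asymmetric epoxidation: with L-(+)-diethyl tartrate the E allylic alcohol should be epoxidized on the face that gives the (2S,3S) epoxy alcohol, as with geraniol, which sets the future C2 carbinol of the chromene by reagent control, while the isolated methylene group is inert to the titanium/hydroperoxide system.

Step 8
Reactants: 14
Product: 15 (2R,3S)-2-(chloromethyl)-3-{2-[(1R,3R)-1,3-dimethyl-2-methylidenecyclohexyl]ethyl}-3-methyloxirane
Conditions: PPh3, CCl4, NaHCO3, reflux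
Reagents that add atoms: tetrachloromethane, ClC(Cl)(Cl)Cl
Why: Appel chlorination of the primary alcohol under bicarbonate buffering, which leaves the epoxide intact (the descriptor at C2 changes only because chlorine changes the priorities).

Step 9
Reactants: 15
Product: 16 (3S)-5-[(1R,3R)-1,3-dimethyl-2-methylidenecyclohexyl]-3-methylpent-1-yn-3-ol
Conditions: n-BuLi (3.2 equiv), THF, −78 → −30 °C; aq. NH4Cl
Reagents that add atoms: none
Why: Base-induced fragmentation of a 2,3-epoxy chloride: lithiation α to chlorine opens the epoxide by β-elimination to a chlorovinyl alkoxide and a second elimination of HCl gives the terminal alkyne; the tertiary C–O bond is never broken, so the carbinol keeps its configuration (S).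

Step 10
Reactants: 17 2,3,4-trimethoxybenzaldehyde
Product: 19 2,3,4-trimethoxyphenol, via aryl formate 18 (not isolated)
Conditions: mCPBA, CH2Cl2, 0 °C → rt; then K2CO3, MeOH, rt
Reagents that add atoms: 3-chloroperoxybenzoic acid, OOC(=O)c1cccc(Cl)c1
Why: Dakin-type Baeyer–Villiger oxidation of an electron-rich benzaldehyde (aryl migration) followed by methanolysis of the formate.

Step 11
Reactants: 19
Product: 20 6-iodo-2,3,4-trimethoxyphenol
Conditions: I2, NaHCO3, THF/H2O, 0 °C
Reagents that add atoms: iodine, II
Why: Electrophilic aromatic iodination of the phenoxide, directed to the only hydrogen-bearing position ortho or para to the phenol oxygen.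

Step 12
Reactants: 20
Product: 21 6-iodo-2,3,4-trimethoxyphenyl acetate
Conditions: Ac2O, pyridine, DMAP (cat.), CH2Cl2, rt
Reagents that add atoms: acetic anhydride, CC(=O)OC(C)=O
Why: O-Acetylation; the ester blocks the phenol so that the ortho-alkynyl phenol cannot close to a benzofuran under the coupling conditions of step 13.

Step 13
Reactants: 16; 21
Product: 22 6-[(3S)-5-[(1R,3R)-1,3-dimethyl-2-methylidenecyclohexyl]-3-hydroxy-3-methylpent-1-yn-1-yl]-2,3,4-trimethoxyphenyl acetate
Conditions: Pd(PPh3)2Cl2 (3 mol%), CuI (5 mol%), Et3N, THF, rt → 40 °C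
Reagents that add atoms: none
Why: Sonogashira coupling of the aryl iodide with the terminal alkyne of the unprotected tertiary propargylic alcohol, which forms the future C4–C4a bond.

Step 14
Reactants: 22
Product: 23 6-[(1Z,3S)-5-[(1R,3R)-1,3-dimethyl-2-methylidenecyclohexyl]-3-hydroxy-3-methylpent-1-en-1-yl]-2,3,4-trimethoxyphenyl acetate
Conditions: H2 (1 atm), Pd/CaCO3 poisoned with Pb(OAc)2, quinoline, EtOAc, rt, stopped after one equivalent of H2
Reagents that add atoms: none
Why: Lindlar semihydrogenation: syn delivery of hydrogen on the poisoned palladium surface should give the Z alkene (the future C3=C4 bond), and the hindered methylene group and the aryl acetate should not react.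

Step 15
Reactants: 23
Product: 24 6-[(1Z,3S)-5-[(1R,3R)-1,3-dimethyl-2-methylidenecyclohexyl]-3-hydroxy-3-methylpent-1-en-1-yl]-2,3,4-trimethoxyphenol
Conditions: K2CO3, MeOH, 0 °C, argon; pH 7 buffer work-up, no silica gel, used at once
Reagents that add atoms: none
Why: Base-catalysed methanolysis of the aryl acetate; acid and silica gel are avoided because the Z tertiary allylic alcohol could otherwise ionize and close onto the phenol oxygen.

Step 16
Reactants: 24
Product: 27 (2S)-2-{2-[(1R,3R)-1,3-dimethyl-2-methylidenecyclohexyl]ethyl}-6,7,8-trimethoxy-2-methyl-2H-chromen-5-ol (target), via quinone monoketal 25 (not isolated), via dienol adduct 26 (not isolated)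
Conditions: graphite anode, Pt cathode, undivided cell, constant current (about 2.1 F/mol), LiClO4, 2,6-lutidine, MeOH, 0 °C; then DBU, 0 °C → rt; then AcOH, rt; light excluded
Reagents that add atoms: methanol, CO (second ketal methoxy group of 25; one of the two is lost again)
Why: Proposed new method: two-electron anodic oxidation of the para-methoxyphenol in methanol should give quinone monoketal 25 (closest known reaction type: anodic ketalization of 4-methoxyphenols to quinone monoketals), in which C8a has become the β-carbon of the C5 dienone. On addition of DBU the tertiary C2 alkoxide, held over C8a by the cis C3=C4 bond, should add in a 6-endo-trig oxa-Michael closure of the pyran ring to give dienol 26 (closest known reaction types: intramolecular oxa-Michael addition of alcohols to cyclohexadienones, and Michael addition–rearomatization of quinone monoketals with carbon, nitrogen and sulfur nucleophiles). Acetic acid should then ionize the C8 ketal of 26 to a cyclohexadienyl cation that loses the C8a proton, so that one methanol leaves and the benzene ring returns with OH at C5 and OMe at C8. No permanent stereocenter is created (C8a is sp2 again) and C2 keeps its S configuration because its C–O bond is never broken, which an oxa-6π closure at O1–C2 could not guarantee. The step needs para over ortho methoxylation of the phenoxonium ion, secured by the C8 methoxy group para to the phenol oxygen, and 1,4- over 1,2-addition of the alkoxide, secured because carbonyl addition is reversible and leads nowhere while the C8a adduct is drained by aromatization. 2,6-Lutidine keeps the electrolysis non-acidic so that the tertiary allylic alcohol of 24 is not ionized toward closure on the phenol oxygen.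

## Compound list

1 | 2,6-dimethylcyclohexan-1-one (cis/trans mixture) | CC1CCCC(C)C1=O | starting material
2 | (S)-1-phenylethylamine | C[C@H](N)c1ccccc1 | starting material
3 | but-3-en-2-one | CC(=O)C=C | starting material
4 | (1S)-N-(2,6-dimethylcyclohexylidene)-1-phenylethan-1-amine | C[C@H](N=C1C(C)CCCC1C)c1ccccc1 | intermediate (not isolated)
5 | 4-[(1R)-1,3-dimethyl-2-{[(1S)-1-phenylethyl]imino}cyclohexyl]butan-2-one | C[C@H](N=C1C(C)CCC[C@]1(C)CCC(C)=O)c1ccccc1 | intermediate (not isolated)
6 | (2R)-2,6-dimethyl-2-(3-oxobutyl)cyclohexan-1-one (both C6 epimers) | O=C1C(C)CCC[C@]1(C)CCC(C)=O | intermediate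
7 | (4aR,8R)-4a,8-dimethyl-4,4a,5,6,7,8-hexahydronaphthalen-2(3H)-one | O=C2C=C1[C@H](C)CCC[C@]1(C)CC2 | intermediate
8 | (4aR,8R)-1,8a-epoxy-4a,8-dimethyloctahydronaphthalen-2(1H)-one (both epoxide faces) | O=C2C3OC31[C@H](C)CCC[C@]1(C)CC2 | intermediate
9 | 4-methylbenzenesulfonylhydrazone of 8 | Cc1ccc(cc1)S(=O)(=O)NN=C2C3OC31[C@H](C)CCC[C@]1(C)CC2 | intermediate (not isolated)
10 | (2R,6R)-2-(but-3-yn-1-yl)-2,6-dimethylcyclohexan-1-one | O=C1[C@H](C)CCC[C@]1(C)CCC#C | intermediate
11 | (1R,3R)-1-(but-3-yn-1-yl)-1,3-dimethyl-2-methylidenecyclohexane | C=C1[C@H](C)CCC[C@]1(C)CCC#C | intermediate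
12 | [(1E)-4-[(1R,3R)-1,3-dimethyl-2-methylidenecyclohexyl]-2-methylbut-1-en-1-yl]dimethylalumane | C=C1[C@H](C)CCC[C@]1(C)CC/C(C)=C/[Al](C)C | intermediate (not isolated)
13 | (2E)-5-[(1R,3R)-1,3-dimethyl-2-methylidenecyclohexyl]-3-methylpent-2-en-1-ol | C=C1[C@H](C)CCC[C@]1(C)CC/C(C)=C/CO | intermediate
14 | [(2S,3S)-3-{2-[(1R,3R)-1,3-dimethyl-2-methylidenecyclohexyl]ethyl}-3-methyloxiran-2-yl]methanol | C=C1[C@H](C)CCC[C@]1(C)CC[C@]2(C)O[C@H]2CO | intermediate
15 | (2R,3S)-2-(chloromethyl)-3-{2-[(1R,3R)-1,3-dimethyl-2-methylidenecyclohexyl]ethyl}-3-methyloxirane | C=C1[C@H](C)CCC[C@]1(C)CC[C@]2(C)O[C@H]2CCl | intermediate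
16 | (3S)-5-[(1R,3R)-1,3-dimethyl-2-methylidenecyclohexyl]-3-methylpent-1-yn-3-ol | C=C1[C@H](C)CCC[C@]1(C)CC[C@](C)(O)C#C | intermediate
17 | 2,3,4-trimethoxybenzaldehyde | COc1ccc(C=O)c(OC)c1OC | starting material
18 | 2,3,4-trimethoxyphenyl formate | COc1ccc(OC=O)c(OC)c1OC | intermediate (not isolated)
19 | 2,3,4-trimethoxyphenol | COc1ccc(O)c(OC)c1OC | intermediate
20 | 6-iodo-2,3,4-trimethoxyphenol | COc1cc(I)c(O)c(OC)c1OC | intermediate
21 | 6-iodo-2,3,4-trimethoxyphenyl acetate | COc1cc(I)c(OC(C)=O)c(OC)c1OC | intermediate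
22 | 6-[(3S)-5-[(1R,3R)-1,3-dimethyl-2-methylidenecyclohexyl]-3-hydroxy-3-methylpent-1-yn-1-yl]-2,3,4-trimethoxyphenyl acetate | C=C1[C@H](C)CCC[C@]1(C)CC[C@](C)(O)C#Cc1cc(OC)c(OC)c(OC)c1OC(C)=O | intermediate
23 | 6-[(1Z,3S)-5-[(1R,3R)-1,3-dimethyl-2-methylidenecyclohexyl]-3-hydroxy-3-methylpent-1-en-1-yl]-2,3,4-trimethoxyphenyl acetate | C=C1[C@H](C)CCC[C@]1(C)CC[C@](C)(O)/C=C\c1cc(OC)c(OC)c(OC)c1OC(C)=O | intermediate
24 | 6-[(1Z,3S)-5-[(1R,3R)-1,3-dimethyl-2-methylidenecyclohexyl]-3-hydroxy-3-methylpent-1-en-1-yl]-2,3,4-trimethoxyphenol | C=C1[C@H](C)CCC[C@]1(C)CC[C@](C)(O)/C=C\c1cc(OC)c(OC)c(OC)c1O | intermediate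
25 | 2-[(1Z,3S)-5-[(1R,3R)-1,3-dimethyl-2-methylidenecyclohexyl]-3-hydroxy-3-methylpent-1-en-1-yl]-4,4,5,6-tetramethoxycyclohexa-2,5-dien-1-one | C=C1[C@H](C)CCC[C@]1(C)CC[C@](C)(O)/C=C\C1=CC(OC)(OC)C(OC)=C(OC)C1=O | intermediate (not isolated)
26 | (2S)-2-{2-[(1R,3R)-1,3-dimethyl-2-methylidenecyclohexyl]ethyl}-6,7,8,8-tetramethoxy-2-methyl-8,8a-dihydro-2H-chromen-5-ol (both C8a epimers) | C=C1[C@H](C)CCC[C@]1(C)CC[C@@]1(C)C=CC2=C(O)C(OC)=C(OC)C(OC)(OC)C2O1 | intermediate (not isolated)
27 | (2S)-2-{2-[(1R,3R)-1,3-dimethyl-2-methylidenecyclohexyl]ethyl}-6,7,8-trimethoxy-2-methyl-2H-chromen-5-ol | C=C1[C@H](C)CCC[C@]1(C)CC[C@@]1(C)C=Cc2c(O)c(OC)c(OC)c(OC)c2O1 | target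

## Step count and risks

Total steps: 16. Longest linear sequence: 13 steps (steps 1–9, then 13–16); the aryl branch (steps 10–12) joins at step 13.

**Risk 1, step 16 (proposed new method).**
- What may go wrong: acid formed at the anode could ionize the tertiary allylic alcohol, so that the phenol oxygen closes the ring instead. After the oxidation, the alkoxide may add reversibly without productive aromatization, or methanol may add to C8a in its place. Further oxidation of the electron-rich product is possible if current is passed while base is present.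
- Fallback (known chemistry, same O1–C8a bond by palladium-catalysed aryl etherification): it sets out from 20 and 16 and returns at 27. Phenol 20 is brominated at its last free ring position (NBS, MeCN, 0 °C) to 5-bromo-6-iodo-2,3,4-trimethoxyphenol F1. This is silylated (TIPSOTf, 2,6-lutidine, CH2Cl2) to (3-bromo-2-iodo-4,5,6-trimethoxyphenoxy)tri(propan-2-yl)silane F2. Sonogashira coupling at the C–I bond with 16 (Pd(PPh3)2Cl2, CuI, Et3N, rt) gives the bromoaryl alkynol F3. Lindlar semihydrogenation gives the Z bromoaryl alkenol F4. Buchwald–Hartwig-type intramolecular etherification of the tertiary alcohol (Pd(OAc)2, 2-(di-tert-butylphosphino)-1,1'-binaphthyl, Cs2CO3, toluene, 80 °C) closes the pyran to the chromene silyl ether F5. TBAF (THF, 0 °C) then gives 27.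

**Risk 2, step 5.**
- What may go wrong: slow carbonyl methylenation at the doubly α-branched ketone, consumption of reagent by the alkyne C–H, or enolization with loss of configuration at C6.
- Fallback (Peterson olefination instead of direct methylenation): it sets out from 10 and returns at 11. Me3SiCH2Li premixed with CeCl3 (THF, −78 °C, one extra equivalent for the alkyne C–H) should add to the ketone without enolization to give (2R,6R)-2-(but-3-yn-1-yl)-2,6-dimethyl-1-[(trimethylsilyl)methyl]cyclohexan-1-ol F6. KH (THF, rt) then eliminates silanolate to give 11.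

**Risk 3, step 14.**
- What may go wrong: over-reduction of the styrene-type alkene and partial Z to E isomerization on the catalyst surface.
- Fallback (Z geometry fixed before the C–C coupling): it sets out from 16 and 21 and returns at 23. Alkynol 16 is iodinated (NIS, AgNO3 cat., acetone) to (3S)-5-[(1R,3R)-1,3-dimethyl-2-methylidenecyclohexyl]-1-iodo-3-methylpent-1-yn-3-ol F7. cis-Reduction with diimide (2-nitrobenzenesulfonohydrazide, Et3N, THF/i-PrOH, rt) gives (1Z,3S)-5-[(1R,3R)-1,3-dimethyl-2-methylidenecyclohexyl]-1-iodo-3-methylpent-1-en-3-ol F8. Iodide 21 is converted by Miyaura borylation (bis(pinacolato)diboron, Pd(dppf)Cl2, KOAc, dioxane, 80 °C) into 2,3,4-trimethoxy-6-(4,4,5,5-tetramethyl-1,3,2-dioxaborolan-2-yl)phenyl acetate F9. Suzuki–Miyaura coupling of F8 with F9 (Pd(PPh3)4, CsF, THF, 60 °C) proceeds with retention of alkene geometry to give 23.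

## Further compounds

F1 | step 16 | 5-bromo-6-iodo-2,3,4-trimethoxyphenol | COc1c(Br)c(I)c(O)c(OC)c1OC
F2 | step 16 | (3-bromo-2-iodo-4,5,6-trimethoxyphenoxy)tri(propan-2-yl)silane | COc1c(Br)c(I)c(O[Si](C(C)C)(C(C)C)C(C)C)c(OC)c1OC
F3 | step 16 | (3S)-1-{2-bromo-3,4,5-trimethoxy-6-[tri(propan-2-yl)silyloxy]phenyl}-5-[(1R,3R)-1,3-dimethyl-2-methylidenecyclohexyl]-3-methylpent-1-yn-3-ol | C=C1[C@H](C)CCC[C@]1(C)CC[C@](C)(O)C#Cc1c(Br)c(OC)c(OC)c(OC)c1O[Si](C(C)C)(C(C)C)C(C)C
F4 | step 16 | (1Z,3S)-1-{2-bromo-3,4,5-trimethoxy-6-[tri(propan-2-yl)silyloxy]phenyl}-5-[(1R,3R)-1,3-dimethyl-2-methylidenecyclohexyl]-3-methylpent-1-en-3-ol | C=C1[C@H](C)CCC[C@]1(C)CC[C@](C)(O)/C=C\c1c(Br)c(OC)c(OC)c(OC)c1O[Si](C(C)C)(C(C)C)C(C)C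
F5 | step 16 | {[(2S)-2-{2-[(1R,3R)-1,3-dimethyl-2-methylidenecyclohexyl]ethyl}-6,7,8-trimethoxy-2-methyl-2H-chromen-5-yl]oxy}tri(propan-2-yl)silane | C=C1[C@H](C)CCC[C@]1(C)CC[C@@]1(C)C=Cc2c(O[Si](C(C)C)(C(C)C)C(C)C)c(OC)c(OC)c(OC)c2O1
F6 | step 5 | (2R,6R)-2-(but-3-yn-1-yl)-2,6-dimethyl-1-[(trimethylsilyl)methyl]cyclohexan-1-ol (either C1 epimer) | C[Si](C)(C)CC1(O)[C@H](C)CCC[C@]1(C)CCC#C
F7 | step 14 | (3S)-5-[(1R,3R)-1,3-dimethyl-2-methylidenecyclohexyl]-1-iodo-3-methylpent-1-yn-3-ol | C=C1[C@H](C)CCC[C@]1(C)CC[C@](C)(O)C#CI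
F8 | step 14 | (1Z,3S)-5-[(1R,3R)-1,3-dimethyl-2-methylidenecyclohexyl]-1-iodo-3-methylpent-1-en-3-ol | C=C1[C@H](C)CCC[C@]1(C)CC[C@](C)(O)/C=C\I
F9 | step 14 | 2,3,4-trimethoxy-6-(4,4,5,5-tetramethyl-1,3,2-dioxaborolan-2-yl)phenyl acetate | COc1cc(B2OC(C)(C)C(C)(C)O2)c(OC(C)=O)c(OC)c1OC
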